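## Retrosynthetic overview

1. Vernolide-B ⇒ 8-O-tigloylation and CBS reduction of 8-ketone **13**; the 5,6-alkene comes from E1cB loss of AcOH from **12**, with the geometry enforced by the ring.
2. Key disconnection C9–C10: an α-keto radical (from a bromoacetyl group on the butenolide) adds to the (Z)-exocyclic enol ether of a 2-ethylidene-oxolane. Oxidation of the C1 radical and MeOH capture give the bridged methyl ketal, close the ten-membered ring, and relay C4 to C10 and C1.
3. The enol ether comes from Au-catalysed 5-exo-dig cyclisation of the C4 tertiary alcohol onto a C1≡C10 alkyne; the bromoketone comes from a vinyl group.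
4. C5–C6 is made by vinylogous aldol of butenolide **3** (from but-2-yne-1,4-diol, vinylMgCl, CO2) with aldehyde **7** (from (S)-2-methylglycidol and 2-butyne).
5. Ring order: butenolide → oxolane (as enol ether) → ten-membered carbocycle and ketal bridge together in the key step.

Assumption: (S)-2-methylglycidol is bought as the single enantiomer. Germacrane numbering (C1–C15) is used to label atoms in intermediates.

## Route

**Step 1**
Reactants: **1** but-2-yne-1,4-diol; **2** vinylmagnesium chloride
Product: **3** 4-ethenyl-3-(hydroxymethyl)furan-2(5H)-one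
Conditions: **2** (4.5 equiv), THF, 65 °C, 16 h; CO2, −20 °C → rt; 2 M HCl
Reagents that add atoms: carbon dioxide, O=C=O (the vinyl group comes from **2**)
Why: Hydroxyl-directed anti-carbomagnesiation of the propargylic dialkoxide (Fallis type) puts vinyl on one alkyne carbon and Mg on the other, cis to a CH2O–; carboxylation and acid lactonisation give the butenolide, and the symmetry of **1** allows only one regioisomer (no stereocentre).

**Step 2**
Reactants: **4** (S)-2-methylglycidol; **5** but-2-yne
Product: **6** (2R)-2-methyl-1,2-bis(trimethylsilyloxy)hept-5-yne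
Conditions: **5** (3 equiv), n-BuLi (2.2 equiv), TMEDA, THF, −20 → 0 °C; **4**, 0 °C → rt; TMSCl (3 equiv), 0 °C
Reagents that add atoms: chlorotrimethylsilane, C[Si](C)(C)Cl (the but-2-ynyl group comes from **5**)
Why: Propargylic lithiation of 2-butyne gives but-2-ynyllithium, which opens the epoxide by SN2 at its CH2 carbon (the minor allenyl isomer is removed by chromatography); the quaternary carbon is untouched, so its geometry is retained (S → R is only a CIP priority change), and the dialkoxide is silylated in the same pot.

**Step 3**
Reactants: **6**
Product: **7** (2R)-2-methyl-2-(trimethylsilyloxy)hept-5-ynal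
Conditions: (COCl)2, DMSO, CH2Cl2, −78 → −30 °C; Et3N
Reagents that add atoms: none
Why: Swern oxidation of silyl ethers: the primary TMS ether is cleaved and oxidised in situ while the hindered tertiary TMS ether survives, giving the non-enolisable α-silyloxy aldehyde with C4 unchanged.

**Step 4**
Reactants: **3**; **7**
Product: **8** {5-[(2R)-1-acetoxy-2-methyl-2-(trimethylsilyloxy)hept-5-yn-1-yl]-4-ethenyl-2-oxo-2,5-dihydrofuran-3-yl}methyl acetate (mixture at C5 and C6)
Conditions: **3**, LiHMDS (2.1 equiv), THF–DMPU, −78 °C; **7**; Ac2O (3 equiv), DMAP (0.1 equiv), −78 → −30 °C; AcOH quench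
Reagents that add atoms: acetic anhydride, CC(=O)OC(C)=O
Why: Two equivalents of base give the alkoxide/2-oxidofuran dianion, which adds to the aldehyde at the γ-carbon (vinylogous aldol; the α-carbon is fully substituted and the alkoxide cannot be expelled), and Ac2O traps both alkoxides to install the final 13-OAc and a 5-OAc leaving group; C5 and C6 form as a mixture that is erased in step 9.

**Step 5**
Reactants: **8**
Product: **9** the 4-(2-bromo-1-hydroxyethyl) analogue of **8** (mixture at C8)
Conditions: NBS (1.1 equiv), THF–H2O (3:1), 0 °C, dark
Reagents that add atoms: N-bromosuccinimide, O=C1CCC(=O)N1Br; water, O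
Why: Bromohydrin formation: the vinyl group is the most nucleophilic alkene (the butenolide alkene is tetrasubstituted and electron-poor, and the alkyne reacts far more slowly), water opens the bromonium ion at the allylic carbon C8, and the new carbinol centre is removed in step 6.

**Step 6**
Reactants: **9**
Product: **10** {5-[(2R)-1-acetoxy-2-hydroxy-2-methylhept-5-yn-1-yl]-4-(bromoacetyl)-2-oxo-2,5-dihydrofuran-3-yl}methyl acetate
Conditions: Dess–Martin periodinane, NaHCO3, CH2Cl2, 0 °C → rt; then 1 M HCl–THF, 0 °C, 15 min
Reagents that add atoms: none
Why: Dess–Martin oxidation of the secondary alcohol gives the α-bromo ketone without touching the tertiary silyl ether, which is then cleaved by brief aqueous acid to free the C4 hydroxyl; no stereocentre is affected.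

**Step 7**
Reactants: **10**
Product: **11** {5-[acetoxy((2R,5Z)-5-ethylidene-2-methyloxolan-2-yl)methyl]-4-(bromoacetyl)-2-oxo-2,5-dihydrofuran-3-yl}methyl acetate
Conditions: [(JohnPhos)Au(MeCN)]SbF6 (2 mol %), 2,6-di-tert-butylpyridine (10 mol %), CH2Cl2, 0 °C → rt; filter through basic alumina and use directly
Reagents that add atoms: none
Why: Gold(I)-catalysed 5-exo-dig hydroalkoxylation of a 4-alkyn-1-ol (favoured by the fully substituted carbinol carbon); anti oxyauration and protodeauration with retention put H trans to O, giving the Z enol ether needed for step 8.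

**Step 8 (key step)**
Reactants: **11**
Product: **12** (1S,4R,10R)-5,13-diacetoxy-1,4-epoxy-1-methoxy-8-oxogermacr-7(11)-en-12,6-olide (mixture at C5 and C6)
Conditions: [Ir(ppy)2(dtbbpy)]PF6 (1 mol %), NaHCO3 (3 equiv), MeOH (20 equiv), MeCN (2 mM), 450 nm LEDs, rt, Ar
Reagents that add atoms: methanol, CO
Why: Proposed new method: the excited Ir(III) catalyst reduces the α-bromo ketone to the electrophilic C9 α-keto radical, which adds to the electron-rich enol ether at C10; the tether from C5 can only reach the oxolane face that carries C5, and with the Z enol ether this gives 10R; the resulting C1 α-alkoxy radical is oxidised (by Ir(IV) or by electron/bromine-atom transfer to more substrate) to the bridged oxocarbenium ion, which methanol can only capture from the open exo face to give 1S; the closest known reactions are intermolecular photoredox atom-transfer oxy-alkylation of enol ethers with α-bromo carbonyl compounds and Curran-type atom-transfer radical macrocyclisations.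

**Step 9**
Reactants: **12**
Product: **13** (1S,4R,5E,10R)-13-acetoxy-1,4-epoxy-1-methoxy-8-oxogermacra-5,7(11)-dien-12,6-olide
Conditions: DBU (1.2 equiv), CH2Cl2, −40 → 0 °C
Reagents that add atoms: none
Why: Vinylogous E1cB elimination: γ-deprotonation gives the 2-oxidofuran, which expels the 5-acetate; both C5/C6 diastereomers converge, and the ten-membered ring allows only the 5E alkene (C4 cis to C7).

**Step 10**
Reactants: **13**
Product: **14** (1S,4R,5E,8S,10R)-13-acetoxy-1,4-epoxy-8-hydroxy-1-methoxygermacra-5,7(11)-dien-12,6-olide
Conditions: (R)-Me-CBS (1 equiv), catecholborane (1.5 equiv), toluene, −78 °C; use crude alcohol at once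
Reagents that add atoms: none
Why: Corey–Bakshi–Shibata reduction: the tetrasubstituted alkenyl carbon C7 is the large group and CH2-9 the small one, so the (R)-catalyst should give the 8S alcohol (by analogy with aryl alkyl ketones), and catecholborane at −78 °C reduces only the ketone (1,2), leaving the lactone, acetate and ketal.

**Step 11**
Reactants: **14**; **15** tiglic acid
Product: **16** vernolide-B
Conditions: **15**, 2,4,6-trichlorobenzoyl chloride, Et3N, toluene, rt; then **14**, DMAP, rt
Reagents that add atoms: none (the tigloyl group comes from **15**)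
Why: Yamaguchi esterification of the hindered allylic alcohol through the mixed anhydride; the C8–O bond is not broken (retention) and the E (tiglate) geometry is the stable one.

## Compound list

1 | but-2-yne-1,4-diol | OCC#CCO | starting material
2 | vinylmagnesium chloride | C=C[Mg]Cl | starting material
3 | 4-ethenyl-3-(hydroxymethyl)furan-2(5H)-one | O=C1OCC(C=C)=C1CO | intermediate
4 | (S)-2-methylglycidol | C[C@]1(CO)CO1 | starting material
5 | but-2-yne | CC#CC | starting material
6 | (2R)-2-methyl-1,2-bis(trimethylsilyloxy)hept-5-yne | C[C@](O[Si](C)(C)C)(CO[Si](C)(C)C)CCC#CC | intermediate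
7 | (2R)-2-methyl-2-(trimethylsilyloxy)hept-5-ynal | O=C[C@](C)(O[Si](C)(C)C)CCC#CC | intermediate
8 | aldol bis-acetate (C4 R; C5/C6 mixture) | CC#CCC[C@@](C)(O[Si](C)(C)C)C(OC(C)=O)C1OC(=O)C(COC(C)=O)=C1C=C | intermediate
9 | bromohydrin of 8 | CC#CCC[C@@](C)(O[Si](C)(C)C)C(OC(C)=O)C1OC(=O)C(COC(C)=O)=C1C(O)CBr | intermediate
10 | bromoacetyl butenolide with free C4–OH | CC#CCC[C@@](C)(O)C(OC(C)=O)C1OC(=O)C(COC(C)=O)=C1C(=O)CBr | intermediate
11 | (Z)-2-ethylidene-oxolane bromoketone | C/C=C1/CC[C@](C)(C(OC(C)=O)C2OC(=O)C(COC(C)=O)=C2C(=O)CBr)O1 | intermediate
12 | (1S,4R,10R)-5,13-diacetoxy-1,4-epoxy-1-methoxy-8-oxogermacr-7(11)-en-12,6-olide | O=C1C[C@@H](C)[C@]2(OC)CC[C@](C)(C(OC(C)=O)C3OC(=O)C(COC(C)=O)=C31)O2 | intermediate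
13 | (1S,4R,5E,10R)-13-acetoxy-1,4-epoxy-1-methoxy-8-oxogermacra-5,7(11)-dien-12,6-olide | O=C1C[C@@H](C)[C@]2(OC)CC[C@](C)(/C=C3/OC(=O)C(COC(C)=O)=C31)O2 | intermediate
14 | 8S-alcohol of 13 | O[C@H]1C[C@@H](C)[C@]2(OC)CC[C@](C)(/C=C3/OC(=O)C(COC(C)=O)=C31)O2 | intermediate
15 | tiglic acid | C/C=C(\C)C(=O)O | starting material
16 | vernolide-B | C/C=C(\C)C(=O)O[C@H]1C[C@@H](C)[C@]2(OC)CC[C@](C)(/C=C3/OC(=O)C(COC(C)=O)=C31)O2 | target

## Step count and risks

Total steps: 11. Longest linear sequence: 10 (steps 2–11, from **4**).

Steps most likely to fail:

1. **Step 8.** The ten-membered radical closure may lose to 1,5-hydrogen transfer from C5–H or to simple reduction, and the C5/C6 diastereomers may cyclise at different rates. Fallback: make C9–C10 intermolecularly by the same radical oxy-alkylation, between a 4-(bromoacetyl)-3-(acetoxymethyl)butenolide and the enol-ether aldehyde derived from **7**, then close the ring at C5–C6 by intramolecular vinylogous aldol and dehydrate. This accepts weaker control at C10.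
2. **Step 4.** The dianion may attack partly at the α-carbon, the aldolate may revert, or the 5-acetate may eliminate early to the wrong (Z) ylidene. Fallback: alkylate the furanolate at C6 with the C4–C5 epoxide made from the diol corresponding to **6** (no C5 oxygen), and introduce the 5,6-alkene after macrocyclisation by γ-selenenylation and selenoxide elimination.
3. **Step 10.** The bicyclic macrocycle may override the catalyst and give the 8R alcohol. Fallback: reduce to the 8R alcohol deliberately (enantiomeric catalyst or substrate-controlled hydride) and install the tiglate with inversion by Mitsunobu reaction with tiglic acid.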